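The easiest thing to take from the readings is one difference: in Friday's run at 8.00 min, E stands at 46.6% and D at 46.8%, an excess of −0.214% in the product, and each reading scatters by 0.5 percentage points. Twice the scatter of such a difference, taken over that product, gives 1.51%, the excess ceiling: the largest excess this early reading can reasonably hide.

| flask | J | Q | G | Z | remark | time |
|---|---|---|---|---|---|---|
| Tuesday's | 0.10 M | 0.10 M | 0.26 M | 2.3 mM | run made earlier |  |
| Sunday's | 0.10 M | 0.10 M | 0.28 M | 2.3 mM | run made earlier |  |
| Friday's | 0.10 M | 0.10 M | 0.42 M | 2.3 mM | run made earlier |  |
| larch | 0.10 M | 0.10 M | 0.200 M | 2.3 mM |  | 2.5 h |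
| maple | 0.10 M | 0.10 M | 0.400 M | 2.3 mM |  | 2.5 h |

| run | time / min | E / % | D / % |
|---|---|---|---|
| Tuesday's | 20.0 | 42.3 | 41.7 |
| Tuesday's | 40.0 | 41.7 | 42.3 |
| Tuesday's | 60.0 | 42.6 | 43.1 |
| Tuesday's | 80.0 | 42.4 | 41.2 |
| Tuesday's | 120 | 41.5 | 42.7 |
| Sunday's | 20.0 | 42.9 | 42.1 |
| Sunday's | 40.0 | 43.1 | 43.7 |
| Sunday's | 60.0 | 43.5 | 43.9 |
| Sunday's | 80.0 | 44.0 | 43.7 |
| Sunday's | 120 | 43.5 | 43.5 |
| Friday's | 8.00 | 46.6 | 46.8 |
| Friday's | 15.0 | 47.0 | 48.5 |
| Friday's | 30.0 | 47.9 | 48.5 |
| Friday's | 60.0 | 49.6 | 49.3 |
| Friday's | 120 | 49.7 | 49.2 |

(readings scatter by 0.5 percentage points)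

- which of the two ends with the higher excess of E over D in the product ("neither" if they lie within 2 percentage points) (larch / maple / neither)
- excess of E over D in the product at the end, larch
- excess of E over D in the product at the end, maple

- Z is single-handed; J and Q are mirror images of each other, charged as a racemate, each of them at the stated concentration
- the numbers in the tables scatter with a standard deviation of 0.5 percentage points
- steps that have been proposed: G + Z + J -> Z + E; G + Z + Q -> Z + D; G -> L; E <-> D; Z <-> X
- an excess is below zero if the other one leads

The flask can be built up one step at a time. With the two catalysed steps on their own, E and D form at rates whose ratio at equal [J] and [Q] is the selectivity factor, and early E against D would read that factor directly. As the faster enantiomer is used up, the comparison drifts: each E comes from a J and each D from a Q, so with equal charges E minus D equals Q left minus J left, and in these two steps an excess stays in the product where the making stops with J and Q left. Adding G → L ends the making early: Tuesday's flask holds more G than J and Q together, 0.26 M against 0.200 M, yet its product stands at 84.2%. Z ⇌ X scales both making rates alike and leaves their ratio alone. Adding E ⇌ D puts a loss into the rate of E minus D in proportion to that difference, and this loss needs no G, so it continues once the making ends and the excess then shrinks. Larch carries less G than Friday's flask, so it should stop at a lower product, where the same selectivity leaves a larger excess, and the ceiling does not pass to it as a bound; if E ⇌ D is what holds the excess down, this reckoning expects larch and maple each below 1.51%, as a working expectation. With one catalyst their excesses should lie on the same side, and the ceiling is smaller than the margin of 2 points, so the expected answer is "neither". It gives an expected size, whereas the forecast names values.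

The forecast says neither, with 0% for larch and 0% for maple: “Neither should show a measurable excess”.

The simulation gives neither, with 0% for larch and 0% for maple, both below the ceiling.

    G + Z + J → Z + E (k = 36.0 M⁻² s⁻¹)
    G + Z + Q → Z + D (k = 15.0 M⁻² s⁻¹)
    G → L (k = 0.00170 s⁻¹)
    E ⇌ D (k = 0.0130 s⁻¹)
    Z ⇌ X (K = 0.500, k = 0.0110 s⁻¹)

The forecast and the flask agree. With E ⇌ D taken away, larch ends at 21.0% instead of 0%, far above the ceiling of 1.51%, and the relaxation half-life of 0.444 min in larch is short against 2.5 h. In the neighbour flask, larch with 0.12 M of G, the ceiling stands as an expectation, an excess below 1.51%, and that flask ends with 23.3% E and 23.3% D, less product than Friday's first reading. The computed excess there is 0%.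

(Readings and results are simulated with constants of no real substance; the scatter is artificial.)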